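Ring A is made last. Its adjacent oxygens on C7 and C8, next to the ring oxygen O1 on C8a, arrive together as the two carbons of vinylene carbonate. In a Diels–Alder reaction a 5-vinyl-4-pyranone serves as the diene through its C5=C6 bond (flavone C4a=C8a) and the vinyl group. One operation forms C6–C7 and C8–C8a and closes the carbocycle with both oxygens in place; dehydrogenation then gives the benzo ring. The precursor is the monocyclic 2-aryl-3-methoxy-5-vinyl-4-pyranone with ring B attached and its 2'-oxygen held as a benzyl ether. It is built by enolate acylation and cyclisation, iodination at C5 and Stille vinylation.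

Key step: step 7

Remark: ring A positions use flavone numbering (O1, C2 … C8a). Compounds 4 and 7 are taken as purchasable. Compound 14 is racemic and its three stereocentres are removed in step 8; the target is achiral.

Step 1
Reactants: 1 3,4-dimethoxyphenol
Product: 2 2-bromo-4,5-dimethoxyphenol
Conditions: NBS (1.0 equiv), MeCN, 0 °C
Reagents that add atoms: N-bromosuccinimide, O=C1CCC(=O)N1Br
Why: Electrophilic aromatic bromination; the position ortho to the hydroxyl and para to the 3-methoxy group is the most activated and least hindered, so one equivalent of NBS at low temperature should brominate only there.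

Step 2
Reactants: 2 2-bromo-4,5-dimethoxyphenol
Product: 3 1-(benzyloxy)-2-bromo-4,5-dimethoxybenzene
Conditions: BnBr, K2CO3, DMF, rt
Reagents that add atoms: benzyl bromide, BrCc1ccccc1
Why: Williamson ether synthesis; the phenoxide is the only nucleophile and the benzylic bromide a reactive electrophile.

Step 3
Reactants: 3 1-(benzyloxy)-2-bromo-4,5-dimethoxybenzene; 4 N,2-dimethoxy-N-methylacetamide
Product: 6 1-[2-(benzyloxy)-4,5-dimethoxyphenyl]-2-methoxyethan-1-one, via aryllithium 5 (not isolated)
Conditions: n-BuLi, THF, −78 °C; then 4, −78 to 0 °C; aq. NH4Cl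
Reagents that add atoms: none
Why: Bromine–lithium exchange is fast at −78 °C, and the aryllithium adds once to the amide because the chelated tetrahedral adduct persists until work-up (Weinreb ketone synthesis), so no tertiary alcohol should form.

Step 4
Reactants: 6 1-[2-(benzyloxy)-4,5-dimethoxyphenyl]-2-methoxyethan-1-one; 7 (E)-3-ethoxyprop-2-enoyl chloride
Product: 9 2-[2-(benzyloxy)-4,5-dimethoxyphenyl]-3-methoxy-4H-pyran-4-one, via ethoxyvinyl diketone 8 (not isolated)
Conditions: LiN(SiMe3)2 (2.1 equiv), THF, −78 °C; then 7, −78 to 0 °C; AcOH quench; then p-TsOH·H2O (cat.), toluene, 60 °C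
Reagents that add atoms: none
Why: Claisen-type C-acylation of the lithium enolate by the acid chloride (the second equivalent of base holds the diketone as its enolate), followed by acid-catalysed 6-endo attack of the aryl ketone enol oxygen on the β-ethoxy enone and loss of ethanol, the classical closure of a 1,3,5-tricarbonyl equivalent to a 4-pyranone.

Step 5
Reactants: 9 2-[2-(benzyloxy)-4,5-dimethoxyphenyl]-3-methoxy-4H-pyran-4-one
Product: 10 2-[2-(benzyloxy)-4,5-dimethoxyphenyl]-5-iodo-3-methoxy-4H-pyran-4-one
Conditions: I2 (2 equiv), pyridine, DMAP (cat.), CHCl3, rt, dark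
Reagents that add atoms: iodine, II
Why: Amine-mediated α-iodination of an enone: the amine adds reversibly to the unsubstituted C6, the enolate formed is iodinated at C5 and the amine is expelled; unactivated iodine should not substitute the alkoxyarene and C2 is blocked, so only C5 should react.

Step 6
Reactants: 10 2-[2-(benzyloxy)-4,5-dimethoxyphenyl]-5-iodo-3-methoxy-4H-pyran-4-one; 11 tributyl(vinyl)stannane
Product: 12 2-[2-(benzyloxy)-4,5-dimethoxyphenyl]-3-methoxy-5-vinyl-4H-pyran-4-one
Conditions: Pd(PPh3)4 (5 mol %), BHT (trace), toluene, 90 °C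
Reagents that add atoms: none
Why: Stille coupling; zerovalent palladium inserts readily into the C5–I bond of the α-iodoenone, vinyl transfers from tin in preference to butyl, and the ethers and the pyranone are inert.

Step 7
Reactants: 12 2-[2-(benzyloxy)-4,5-dimethoxyphenyl]-3-methoxy-5-vinyl-4H-pyran-4-one; 13 vinylene carbonate
Product: 14 racemic endo adduct, 2-[2-(benzyloxy)-4,5-dimethoxyphenyl]-3-methoxy-4-oxo-6,7,8,8a-tetrahydro-4H-chromene-7,8-diyl carbonate (alkene at C4a=C5; H-7, H-8 and H-8a all cis)
Conditions: 13 (10 equiv), BHT (cat.), o-xylene, sealed tube, 160 °C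
Reagents that add atoms: none
Why: A concerted, suprafacial [4+2] cycloaddition joins the s-cis diene made of the pyranone C5=C6 bond (flavone C4a=C8a) and the vinyl group to the C=C bond of vinylene carbonate, forming C6–C7 and C8–C8a and leaving the remaining alkene at C4a=C5. The closest known reaction type is the Diels–Alder reaction of 3-vinylchromones acting as dienes, and vinylene carbonate is an established thermal dienophile. Ring A, the only ring formed, is closed by intermolecular cycloaddition that makes both σ bonds in one step. The cis relation of the C7 and C8 oxygens follows from the Z geometry locked in the cyclic dienophile, and the relation of H-8a to them from endo approach of the carbonate under the diene; the adduct is racemic and all three centres vanish in step 8, so an exo share is harmless. The selectivity needed is that the vinyl/C5=C6 pair reacts and not C2=C3: only that pair is a planar s-cis 1,3-diene, whereas C2=C3 is tetrasubstituted and screened by aryl and methoxy, and the symmetric dienophile raises no regiochemical question. Excess dienophile and a radical inhibitor should suppress dimerisation of the diene.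

Step 8
Reactants: 14 racemic endo adduct
Product: 15 2-[2-(benzyloxy)-4,5-dimethoxyphenyl]-3-methoxy-4-oxo-4H-chromene-7,8-diyl carbonate
Conditions: DDQ (2.5 equiv), 1,4-dioxane, 90 °C
Reagents that add atoms: none
Why: DDQ dehydrogenation (aromatisation): hydride abstraction from C8a–H (allylic and α to O1) and proton loss from C6 give a 7,8-dihydro compound that is dehydrogenated again to the benzo ring; the cyclic carbonate holds both oxygens as poor leaving groups and no base is present, so C–H loss should outrun elimination.

Step 9
Reactants: 15 2-[2-(benzyloxy)-4,5-dimethoxyphenyl]-3-methoxy-4-oxo-4H-chromene-7,8-diyl carbonate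
Product: 17 2-[2-(benzyloxy)-4,5-dimethoxyphenyl]-3,7,8-trimethoxy-4H-chromen-4-one, via catechol 16 (not isolated)
Conditions: K2CO3, MeOH, rt, argon; concentrate; then MeI, K2CO3, DMF, rt
Reagents that add atoms: iodomethane, CI
Why: Methanolysis (transesterification) of the activated aryl carbonate frees the catechol, which is methylated in the same flask by Williamson alkylation before air can oxidise it; O7 and O8 are the only free hydroxyls.

Step 10
Reactants: 17 2-[2-(benzyloxy)-4,5-dimethoxyphenyl]-3,7,8-trimethoxy-4H-chromen-4-one
Product: 18 2-(2-hydroxy-4,5-dimethoxyphenyl)-3,7,8-trimethoxy-4H-chromen-4-one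
Conditions: H2 (1 atm), Pd/C (10 wt % Pd), EtOAc–MeOH, rt
Reagents that add atoms: none
Why: Catalytic hydrogenolysis of the benzyl aryl ether; the tetrasubstituted, conjugated C2=C3 bond and the methyl ethers should not be reduced at one atmosphere and room temperature.

Compound list
1 | 3,4-dimethoxyphenol | COc1ccc(O)cc1OC | starting material
2 | 2-bromo-4,5-dimethoxyphenol | COc1cc(O)c(Br)cc1OC | intermediate
3 | 1-(benzyloxy)-2-bromo-4,5-dimethoxybenzene | COc1cc(OCc2ccccc2)c(Br)cc1OC | intermediate
4 | N,2-dimethoxy-N-methylacetamide | COCC(=O)N(C)OC | starting material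
5 | [2-(benzyloxy)-4,5-dimethoxyphenyl]lithium (formed in the flask) | [Li]c1cc(OC)c(OC)cc1OCc1ccccc1 | intermediate
6 | 1-[2-(benzyloxy)-4,5-dimethoxyphenyl]-2-methoxyethan-1-one | COCC(=O)c1cc(OC)c(OC)cc1OCc1ccccc1 | intermediate
7 | (E)-3-ethoxyprop-2-enoyl chloride | CCO/C=C/C(Cl)=O | starting material
8 | (E)-1-[2-(benzyloxy)-4,5-dimethoxyphenyl]-5-ethoxy-2-methoxypent-4-ene-1,3-dione (formed in the flask, racemic at C2, largely enolised) | CCO/C=C/C(=O)C(OC)C(=O)c1cc(OC)c(OC)cc1OCc1ccccc1 | intermediate
9 | 2-[2-(benzyloxy)-4,5-dimethoxyphenyl]-3-methoxy-4H-pyran-4-one | COc1cc(OCc2ccccc2)c(-c2occc(=O)c2OC)cc1OC | intermediate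
10 | 2-[2-(benzyloxy)-4,5-dimethoxyphenyl]-5-iodo-3-methoxy-4H-pyran-4-one | COc1cc(OCc2ccccc2)c(-c2occ(I)c(=O)c2OC)cc1OC | intermediate
11 | tributyl(vinyl)stannane | C=C[Sn](CCCC)(CCCC)CCCC | starting material
12 | 2-[2-(benzyloxy)-4,5-dimethoxyphenyl]-3-methoxy-5-vinyl-4H-pyran-4-one | COc1cc(OCc2ccccc2)c(-c2occ(C=C)c(=O)c2OC)cc1OC | intermediate
13 | vinylene carbonate (1,3-dioxol-2-one) | O=C1OC=CO1 | starting material
14 | racemic endo adduct, 2-[2-(benzyloxy)-4,5-dimethoxyphenyl]-3-methoxy-4-oxo-6,7,8,8a-tetrahydro-4H-chromene-7,8-diyl carbonate, H-7, H-8, H-8a all cis (one enantiomer drawn) | COC1=C(c2cc(OC)c(OC)cc2OCc2ccccc2)O[C@H]2[C@H]3OC(=O)O[C@H]3CC=C2C1=O | intermediate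
15 | 2-[2-(benzyloxy)-4,5-dimethoxyphenyl]-3-methoxy-4-oxo-4H-chromene-7,8-diyl carbonate | COc1cc(OCc2ccccc2)c(-c2oc3c4OC(=O)Oc4ccc3c(=O)c2OC)cc1OC | intermediate
16 | 2-[2-(benzyloxy)-4,5-dimethoxyphenyl]-7,8-dihydroxy-3-methoxy-4H-chromen-4-one (formed in the flask) | COc1cc(OCc2ccccc2)c(-c2oc3c(O)c(O)ccc3c(=O)c2OC)cc1OC | intermediate
17 | 2-[2-(benzyloxy)-4,5-dimethoxyphenyl]-3,7,8-trimethoxy-4H-chromen-4-one | COc1cc(OCc2ccccc2)c(-c2oc3c(OC)c(OC)ccc3c(=O)c2OC)cc1OC | intermediate
18 | 2-(2-hydroxy-4,5-dimethoxyphenyl)-3,7,8-trimethoxy-4H-chromen-4-one | COc1cc(O)c(-c2oc3c(OC)c(OC)ccc3c(=O)c2OC)cc1OC | target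

Total step count: 10. Longest linear sequence: 10 steps (1 to 18).

Steps most likely to fail

Step 7. The cycloaddition may be slow because the donor–acceptor diene and the weakly activated dienophile are poorly matched, so that thermal dimerisation or polymerisation of the diene and of vinylene carbonate outpaces adduct formation. The fallback reverses the electronic demand and sets out from 12. An electron-rich dienophile, 1,2-dimethoxyethene F1, is made from commercial 1,1,2-trimethoxyethane by acid-catalysed loss of methanol (KHSO4 cat., distillation). Heating 12 with excess F1 and BHT in toluene in a sealed tube at 140 °C should give the 7,8-dimethoxy tetrahydro adduct F2 as a mixture of diastereomers. Dehydrogenation of F2 with DDQ in dioxane, as in step 8, should lead directly to 17, so steps 8 and 9 are bypassed.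

Step 8. Aromatisation may proceed by loss of a ring oxygen, through ionisation or elimination of an allylic C–O bond in the dihydro stage helped by the acidic hydroquinone, or the oxidation may stall after the first dehydrogenation. The fallback adjusts the oxidation level at the two carbinol carbons and sets out from 14. Brief methanolysis (K2CO3 cat., MeOH, 0 °C) should give the all-cis diol F3. Swern oxidation (DMSO, (COCl)2, CH2Cl2, −78 °C, then Et3N) should give the 7,8-dione F4, which is not isolated: it is the keto tautomer of a catechol and should enolise to 16 under the amine. The route is rejoined at 16, which is methylated as in the second stage of step 9.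

Step 5. Conjugate addition of the amine to the electron-rich pyranone may be too slow, so that iodination stalls, and stronger electrophilic activation would divert iodine to ring B. The fallback introduces iodine at an open-chain enaminone while the ring closes and sets out from 6. C-Acetylation under soft enolisation (MgBr2·OEt2, i-Pr2NEt, AcCl, CH2Cl2) should give the diketone 1-[2-(benzyloxy)-4,5-dimethoxyphenyl]-2-methoxybutane-1,3-dione F5. Condensation of its methyl group with N,N-dimethylformamide dimethyl acetal (toluene, 80 °C) should give the enaminone F6. Iodine in CHCl3 at room temperature should iodinate the enaminone carbon; the enol oxygen then closes onto the iminium carbon and dimethylamine is lost, which returns the route to 10.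

Further compounds
F1 | step 7 | 1,2-dimethoxyethene (E/Z mixture) | COC=COC
F2 | step 7 | 2-[2-(benzyloxy)-4,5-dimethoxyphenyl]-3,7,8-trimethoxy-6,7,8,8a-tetrahydro-4H-chromen-4-one (mixture of racemic diastereomers) | COC1=C(c2cc(OC)c(OC)cc2OCc2ccccc2)OC2C(OC)C(OC)CC=C2C1=O
F3 | step 8 | racemic 2-[2-(benzyloxy)-4,5-dimethoxyphenyl]-7,8-dihydroxy-3-methoxy-6,7,8,8a-tetrahydro-4H-chromen-4-one, H-7, H-8, H-8a all cis | COC1=C(c2cc(OC)c(OC)cc2OCc2ccccc2)O[C@H]2[C@@H](O)[C@@H](O)CC=C2C1=O
F4 | step 8 | 2-[2-(benzyloxy)-4,5-dimethoxyphenyl]-3-methoxy-6,8a-dihydro-4H-chromene-4,7,8-trione (racemic, not isolated) | COC1=C(c2cc(OC)c(OC)cc2OCc2ccccc2)OC2C(=O)C(=O)CC=C2C1=O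
F5 | step 5 | 1-[2-(benzyloxy)-4,5-dimethoxyphenyl]-2-methoxybutane-1,3-dione (racemic) | CC(=O)C(OC)C(=O)c1cc(OC)c(OC)cc1OCc1ccccc1
F6 | step 5 | (E)-1-[2-(benzyloxy)-4,5-dimethoxyphenyl]-5-(dimethylamino)-2-methoxypent-4-ene-1,3-dione (racemic) | CN(C)/C=C/C(=O)C(OC)C(=O)c1cc(OC)c(OC)cc1OCc1ccccc1
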